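At constant temperature, two flasks run for 20 min and differ in one charge, the protic impurity.

    released group → by-product carried off (k1 = 0.0024 s⁻¹)
    second end groups + protic impurity → quenched reagent (k2 = 1.2 L mol⁻¹ s⁻¹)
    first end groups + second end groups ⇌ links + released group (K3 = 0.95, k3 = 0.22 L mol⁻¹ s⁻¹)

| setting | Wednesday's | Friday's |
|---|---|---|
| first end groups | 0.037 M | 0.037 M |
| second end groups | 0.0407 M | 0.0407 M |
| protic impurity | 3.70 mM | 2.50 mM |
| time | 20 min | 20 min |

- each molecule carries two end groups: a chain counts once for every two ends that are left, dead ends included; the units are half of the end groups of the two monomers charged
- run time (Wednesday's): 20 min

- which of the two ends with the longer chains by the average number of monomer units in a chain (unreacted monomers counted as chains of one) ("neither" if they lie within 10%) (Wednesday's / Friday's / neither)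
- average number of monomer units in a chain (unreacted monomers counted as chains of one) at the end, Wednesday's
- average number of monomer units in a chain (unreacted monomers counted as chains of one) at the end, Friday's

We keep a ledger of ends. The end stock, 77.7 mM, is the sum of the two charges of end groups. Each link strikes off two ends, while a quenched end stays on the books as a dead end. So the chain length is the end stock divided by what remains after two ends per c(links) are struck off.

We book the impurity as quenched first: at Wednesday's charges its half-life against second end groups, 0.237 min, is shorter than the 1.3 min of first end groups by the forward rate of the linking step.

| Entry | Wednesday's | Friday's |
|---|---|---|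
| first end groups | 0.037 M | 0.037 M |
| second end groups charged | 0.0407 M | 0.0407 M |
| lost to quenching | 3.70 mM | 2.50 mM |
| live second ends | 37.0 mM | 38.2 mM |

In Friday's flask the first end groups are the limiting reagent of the linking, with a surplus of live second ends of 1.20 mM. With the first end groups used up, the ledger leaves c(second end groups) minus c(first end groups) in either flask, which gives a ceiling of 21.0, and the impurity does not enter it. The end stock is the same in both flasks, so by the ledger their lengths differ through c(links). Our reckoning stops here, since it does not give c(links) at 20 min.

The forecast says 3.06 for Wednesday's, 3.18 for Friday's and neither, and its reasoning runs that “progress is limited by removal of the released group”.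

The flasks give 3.04 and 3.15, so the answer is neither. Links stand at 70.5% of the first end groups charged in Wednesday's flask and 71.6% in Friday's, and the ledger turns Wednesday's figure into 3.04.

The neighbour of Wednesday's flask is charged with 0.022 M of first end groups, so its end stock is 62.7 mM. Links reach 84.8% of its first end groups, more than the 70.5% of Wednesday's. The ledger strikes off two ends per link and gives 2.47, under its ceiling of 3.35. The neighbour ends at 2.47, shorter than Wednesday's 3.04.

The rate constants are invented; the run is a simulation.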